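The data are calculated from invented constants.

The ratio JiVy/JiJo is the number I want: in this flask solid Xo feeds dissolved Ji, and Ji turns Vy into JiVy and Jo into JiJo.

| flask | Vy | Jo | Xo | remark | time |
|---|---|---|---|---|---|
| alder | 0.10 M | 0.10 M | 0.33 M | run made earlier |  |
| flask | 0.10 M | 0.10 M | 0.220 M |  | 6.0 d |

- alder (time / h: JiVy / %, JiJo / %): 6.00: 1.4, 0.3; 12.0: 1.9, 1.4; 20.0: 4.0, 2.6; 25.0: 5.3, 3.9; 30.0: 6.9, 4.6; 40.0: 10.9, 5.9

(each reading ± 0.5 percentage points)

- Ji is single-handed; Vy and Jo are mirror images of each other, charged as a racemate, each of them at the stated concentration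
- solid, in amounts per volume of the solution: Xo
- the analysis behind the earlier runs scatters by 0.5 percentage points, standard deviation
- at the start none of Xo is in solution
- an excess is the difference of the two amounts in percent of their sum
- an excess is below zero if the other one leads
- the handed part of Ji does not stay in what it makes, so the products of the two hands are mirror images too

1. JiVy and JiJo together, in percent of the Vy and Jo charged together, at 6.0 d
2. excess of JiVy over JiJo in the product at 6.0 d
3. whether the exchange between Vy and Jo keeps pace with the reaction: how far the product's excess at 6.0 d gets from its value without exchange to its value with instant exchange (above 80% keeps pace, below 20% hardly takes part, else lags behind)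

I add the columns of the alder run: JiVy comes to 30.4% and JiJo to 18.7%. Their quotient is s = 1.63, the selectivity factor: the rate of JiVy formation over that of JiJo at equal cVy and cJo. It is a reading, and each entry scatters by 0.5 percentage points.

Now I solve both ends. With instant exchange, cVy and cJo stay equal, so the excess is (s − 1)/(s + 1) = 23.8% at any conversion. Without exchange, once half of the Jo has reacted, the Vy left is 32.3% of its charge, so conversion is 58.8% and the excess 15.0%.

Row against row, the ratio read in the alder run is 1.54 up to 25.0 h and 1.70 afterwards, higher rather than lower. That is a weak hint, but I commit to the instant end: about 23.8%, keeping pace. The forecast differs from me on the excess and on pace: it gives 50% (33% to 72%) of product, an excess of 20% (13% to 29%) and "lags behind", which it calls “a tentative guess”.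

The flask gives 56.3% of product, an excess of 24.8%, and its exchange keeps pace, at 88% of the way.

    Ji + Vy → JiVy (k = 3.40 × 10⁻⁴ M⁻¹ s⁻¹)
    Ji + Jo → JiJo (k = 2.00 × 10⁻⁴ M⁻¹ s⁻¹)
    Vy ⇌ Aj (K = 0.0870, k = 3.70 × 10⁻⁵ s⁻¹)
    Jo ⇌ Aj (K = 0.0870, k = 3.70 × 10⁻⁵ s⁻¹)
    Aj → Ky (k = 6.80 × 10⁻⁶ s⁻¹)
    Ji ⇌ Dx (K = 1.50, k = 6.50 × 10⁻⁶ s⁻¹)
    Xo ⇌ Ji, rate k7*(cs7 - [Ji]) while solid is left; crystals form when [Ji] > cs7 (solubility = 23.0 mM, k = 1.60 × 10⁻⁵ s⁻¹)

Among what is left in the flask at 6.00 d, Jo leads Vy by an excess of 1.83%. The product ratio there is 1.66, against s of 1.63. The neighbour flask charged with 0.088 M of Xo reaches 41.5%; s puts its excess at 23.8%, and it stands at 25.0%.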